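The readings were computed with made-up constants; the scatter is artificial.

Between 2.00 h and 4.00 h of Sunday's run the free monomer fell by 7.6 percentage points, more than the monomer in chains, yet that fell too, by 3.5 points. The sum of the two forms therefore fell.

| flask | free monomer | protic impurity | initiator | remark | time |
|---|---|---|---|---|---|
| Sunday's | 0.46 M | 0.69 M | 0.5 mol% | run made earlier |  |
| epsilon | 0.46 M | 0.460 M | 0.5 mol% |  | 20 h |
| beta | 0.46 M | 0.460 M | 2 mol% |  | 20 h |

Sunday's run (percent of the free monomer charged)

| time / h | monomer in chains / % | free monomer / % |
|---|---|---|
| 0.333 | 9.6 | 77.3 |
| 0.667 | 20.2 | 57.1 |
| 1.00 | 30.0 | 41.6 |
| 2.00 | 37.9 | 21.8 |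
| 4.00 | 34.4 | 14.2 |

(standard deviation of a reading: 0.5 percentage points)

- the average divides the monomer in chains by the number of chains begun, living and dead together
- the earlier runs were read with a standard deviation of 0.5 percentage points
- the earlier runs do not show the number of chains; that part of a forecast is a guess
- no earlier run changes the charge of protic impurity; that part of a forecast is a guess
- no earlier run changes the charge of initiator; that part of a forecast is a guess

- which of the two ends with the longer chains by the average number of monomer units in a chain (chains begun, living or dead) ("neither" if they lie within 10 %) (epsilon / beta / neither)
- average number of monomer units in a chain (chains begun, living or dead) at the end, epsilon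
- average number of monomer units in a chain (chains begun, living or dead) at the end, beta

I took this loss to be protic impurity consuming free monomer mole for mole. The logarithmic fall of Sunday's remaining impurity over that interval, reckoned from the missing monomer and divided by the free monomer present, gave a rate constant, as a reading, of 0.644 /M/h.

I guessed that free monomer in epsilon and beta would hold at Sunday's last reading, 14.2 %. Epsilon and beta charge impurity and monomer equally, so free monomer plus monomer in chains, the pool, should then decay pseudo-first-order with a drain time, the time for a fall by a factor e, of 23.8 h. Two times matter: this one and the 20 h of the run.

Adding the first 4.00 h, integrated from Sunday's free monomer, I reckoned for epsilon and beta alike a pool of 34.1 % at the end, so 19.9 % in chains. Guessing one chain per initiator, I expected 39.8 units in epsilon and 9.94 in beta.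

The forecast, unlike my figures, named epsilon as longer, with 65 units against 26 in beta, holding that in beta “propagation beats the side reaction”.

The simulation gave epsilon as longer, with 23.8 units against 5.37 in beta.

    free monomer + living end → monomer in chains + living end, rate k1*[living end]*[free monomer] (k = 390 /M/h)
    living end + monomer in chains → dead end (k = 0.0943 /M/h)
    monomer in chains + living end → free monomer + living end, rate k3*[living end] as long as [monomer in chains] is above zero (k = 33.5 /h)
    protic impurity + free monomer → quenched substrate (k = 0.687 /M/h)
    free monomer + initiator → living end + monomer in chains (k = 8.73 /M/h)

Epsilon had not come to rest at 20 h. Its free monomer stood at 15.5 % at 10.0 h and 16.4 % at 20.0 h, while monomer in chains fell from 31.5 % to 11.9 %. At 200 h epsilon held 1.61 % free monomer and 1.74 % of its impurity, and the average length was 0.00189 units.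

For epsilon read at 12 h, the drain time gives a pool of 47.7 %, hence 67.0 units. The simulation gave 53.8.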